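all flasks: X 0.0469 M
- violet: Z 0.027 M; run made earlier
- ochre: Z 0.39 M; run made earlier
- dusk: Z 0.030 M; time 2.5 d
- winter: Z 0.060 M; time 2.5 d
- spring: Z 0.12 M; time 2.5 d
- dawn: Z 0.25 M; time 2.5 d
- autumn: Z 0.50 M; time 2.5 d

| run | time / h | J / % | Z / % |
|---|---|---|---|
| violet | 3.00 | 1.3 | 85.0 |
| violet | 6.00 | 6.4 | 74.9 |
| violet | 10.0 | 8.5 | 61.4 |
| violet | 15.0 | 11.2 | 49.7 |
| violet | 25.0 | 15.5 | 34.5 |
| violet | 40.0 | 20.0 | 22.0 |
| ochre | 3.00 | 1.8 | 91.4 |
| ochre | 6.00 | 0.8 | 86.7 |
| ochre | 10.0 | 1.5 | 86.7 |
| ochre | 15.0 | 0 | 87.0 |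
| ochre | 25.0 | 0 | 84.9 |
| ochre | 40.0 | 0 | 86.5 |

(readings scatter by 1 percentage point)

- "hardly changes" means that all values lie within two and a half points (for a concentration: within two and a half percent of the largest)

* [J] at the end for dusk, winter, spring, dawn, autumn, in this order
* how that number moves from the first to the last of them (falls, then rises / falls all the way / hardly changes / rises all the way / rises, then falls)

**Compare runs.** Set ochre beside violet: at 15.0 h ochre's Z reads 87.0 %, higher than violet's 49.7 %, and ochre's readings stay near it. Take Z and X as reacting one to one, which puts ochre's floor at 88.0 % of its Z, close to those readings.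

**Read the constant.** Replace the curve by its mean. Over violet's first 10.0 h, X averages 0.0417 M, and the logarithmic fall of Z to 61.4 % then gives a reading of 1.17 M⁻¹ h⁻¹.

**Define exposure.** In spring, dawn and autumn Z is charged higher than X, so take the Z charge less the X charge as a working floor for Z and, as an approximation, let X decay against it in a pseudo-first-order way, X being the limiting reagent. The floor exposure, floor times time, is 4.39 M·h for spring. My reckoning from it leaves 0.588 % of spring's X. Now check the error: Z stands above its floor early, which adds 0.424 M·h and gives 0.358 %. Expect spring's X between these two values.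

**Climb the ladder.** Take one over the constant times the floor as X's clock: autumn 1.89 h, dawn 4.21 h, spring 11.7 h, then the asked 60 h. Expect X to end early in autumn and dawn, while Z stays high. Watch J there: ochre's J reads 0 % at 15.0 h, after an exposure of 5.15 M·h, whereas violet's J at 40.0 h reads a quarter of the Z used. In winter Z is charged at 0.060 M, too near X's 0.0469 M for this clock to hold, and in dusk Z is charged below X. So look for the highest J near winter.

**The forecast.** It gives 0.0058 M, 0.0067 M, 0.0025 M, 1.000 × 10⁻⁴ M and 0 M, so rises, then falls. Its ground reads: “More Z uses up X first, then excess Z destroys J, so J rises, then falls.”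

    Z + X → J (k = 8.60 × 10⁻⁵ M⁻¹ s⁻¹)
    Z + X → Q (k = 9.00 × 10⁻⁵ M⁻¹ s⁻¹)
    Z + X → E (k = 1.40 × 10⁻⁴ M⁻¹ s⁻¹)
    Z + J → G (k = 7.90 × 10⁻⁵ M⁻¹ s⁻¹)

**The result.** The flask gives 0.00620 M, 0.00803 M, 0.00456 M, 5.82 × 10⁻⁴ M and 8.74 × 10⁻⁶ M, so rises, then falls, and spring's 0.00456 M stands above the forecast's 0.0025 M. At 2.50 d spring's X stands at 0.557 % of its charge, and the floor exposure of 4.39 M·h gave 0.588 %. On dawn at 1.25 d, the exposure is 6.09 M·h, which gives 0.0802 %, and dawn's X then stands at 0.0955 %.

(The numbers in the tables come from a simulation from invented constants.)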